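The route rests on cutting the C1''–C2'' bond of the C6 prenyl group, which sits on ring A between the C5 and C7 oxygens. C1'' enters as the formyl carbon of 2,4,6-trihydroxybenzaldehyde and becomes the exocyclic methylene of an ortho-quinone methide. An intact 2-methylprop-1-enyl Grignard reagent adds to it, so the prenyl group is installed regiospecifically in one operation. The precursor is an ortho-(Boc-oxy)benzyl alcohol with a MOM ether on the other ortho oxygen and a THP acetal on the para oxygen. Directed lithiation/acetylation, chromone formation and a palladium-catalysed asymmetric conjugate arylation with the ring B boronic acid then build the (2S)-flavanone.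

Key step: step 5

Remark: the oxygen para to the benzylic carbon carries a THP acetal, not a silyl ether, because it must later flank an aryllithium without O-to-C silyl migration and be freed in the presence of MOM ethers. Its acetal carbon is the only stereocentre in 3–16 and is carried as the racemate. The ligand hand in step 13 is chosen on the assumption that the chromone shows the facial preference known for other cyclic enones with this ligand class.

Step 1
Reactants: 1 2,4,6-trihydroxybenzaldehyde; 2 3,4-dihydro-2H-pyran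
Product: 3 2,6-dihydroxy-4-(oxan-2-yloxy)benzaldehyde
Conditions: 2 (1.1 equiv), PPTS (cat.), THF–CH2Cl2, 0 °C to rt
Reagents that add atoms: 3,4-dihydro-2H-pyran, C1=COCCC1
Why: Acid-catalysed tetrahydropyranylation (addition of a phenol to an enol ether) should take place at the C4 hydroxyl, the only one not held in a hydrogen bond to the formyl oxygen.

Step 2
Reactants: 3 2,6-dihydroxy-4-(oxan-2-yloxy)benzaldehyde; 4 chloromethyl methyl ether
Product: 5 2-hydroxy-6-(methoxymethoxy)-4-(oxan-2-yloxy)benzaldehyde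
Conditions: 4 (1.1 equiv), iPr2NEt, CH2Cl2, 0 °C
Reagents that add atoms: chloromethyl methyl ether, COCCl
Why: Williamson-type O-alkylation with an α-chloro ether should stop after one of the two equivalent ortho hydroxyls, because the remaining one is locked in a strong hydrogen bond to the aldehyde.

Step 3
Reactants: 5 2-hydroxy-6-(methoxymethoxy)-4-(oxan-2-yloxy)benzaldehyde; 6 di-tert-butyl dicarbonate
Product: 7 tert-butyl [2-formyl-3-(methoxymethoxy)-5-(oxan-2-yloxy)phenyl] carbonate
Conditions: 6, iPr2NEt, DMAP (cat.), THF, 0 °C to rt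
Reagents that add atoms: di-tert-butyl dicarbonate, CC(C)(C)OC(=O)OC(=O)OC(C)(C)C
Why: DMAP-catalysed O-acylation converts the last, hydrogen-bonded phenol into its tert-butyl carbonate, the standard entry to ortho-(Boc-oxy)benzaldehydes.

Step 4
Reactants: 7 tert-butyl [2-formyl-3-(methoxymethoxy)-5-(oxan-2-yloxy)phenyl] carbonate
Product: 8 tert-butyl [2-(hydroxymethyl)-3-(methoxymethoxy)-5-(oxan-2-yloxy)phenyl] carbonate
Conditions: BH3·THF, THF, 0 °C; then MeOH
Reagents that add atoms: none
Why: Borane reduction of the aldehyde passes through a neutral alkoxyborane that is too weakly nucleophilic to attack the neighbouring carbonate, whereas a borohydride would give an alkoxide and trigger premature Boc transfer; carbonate and acetals are inert to BH3 at 0 °C.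

Step 5
Reactants: 8 tert-butyl [2-(hydroxymethyl)-3-(methoxymethoxy)-5-(oxan-2-yloxy)phenyl] carbonate; 9 2-methylprop-1-enylmagnesium bromide
Product: 12 3-(methoxymethoxy)-2-(3-methylbut-2-en-1-yl)-5-(oxan-2-yloxy)phenol, via benzylic tert-butyl carbonate magnesium phenoxide 10 (not isolated), via ortho-quinone methide 11 (not isolated)
Conditions: 9 (3 equiv), THF, −78 °C to 0 °C; then aq. NH4Cl
Reagents that add atoms: 2-methylprop-1-enylmagnesium bromide, CC(C)=C[Mg]Br
Why: The first equivalent of 9 deprotonates the benzylic alcohol, the alkoxide attacks the neighbouring carbonate carbonyl so that the Boc group moves from the phenolic to the benzylic oxygen (10), and the phenoxide then expels tert-butyl carbonate in a 1,4-elimination to give the ortho-quinone methide 11. A second equivalent of 9 adds through its sp2 carbon to the exocyclic methylene (1,4-addition driven by rearomatisation), forming C1''–C2'' and the magnesium phenoxide of 12. The closest known reaction type is the low-temperature anionic generation of ortho-quinone methides from ortho-(Boc-oxy)benzyl alcohols with Grignard reagents and their conjugate alkylation or alkenylation to ortho-substituted phenols. No ring is closed and no stereocentre is formed. The step needs conjugate addition to outrun dimerisation or cycloaddition of 11, which slow generation of 11 at low temperature in the presence of excess 9 should secure. Regiochemistry needs no control, because C1'' is the former formyl carbon on the ring carbon already flanked by the oxygens that become O5 and O7, and the C2''=C3'' alkene arrives preformed, so neither O-alkylation nor allylic transposition can occur.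

Step 6
Reactants: 12 3-(methoxymethoxy)-2-(3-methylbut-2-en-1-yl)-5-(oxan-2-yloxy)phenol; 4 chloromethyl methyl ether
Product: 13 2-[3,5-bis(methoxymethoxy)-4-(3-methylbut-2-en-1-yl)phenoxy]oxane
Conditions: 4, iPr2NEt, CH2Cl2, 0 °C to rt
Reagents that add atoms: chloromethyl methyl ether, COCCl
Why: O-alkylation of the newly freed, non-chelated phenol gives an arene with a mirror plane, in which the two remaining ring C–H positions are equivalent.

Step 7
Reactants: 13 2-[3,5-bis(methoxymethoxy)-4-(3-methylbut-2-en-1-yl)phenoxy]oxane; 14 N-methoxy-N-methylacetamide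
Product: 16 1-[2,4-bis(methoxymethoxy)-3-(3-methylbut-2-en-1-yl)-6-(oxan-2-yloxy)phenyl]ethan-1-one, via aryllithium 15 (not isolated)
Conditions: n-BuLi (1.2 equiv), THF, −20 °C to 0 °C; then 14, −78 °C to 0 °C; then aq. NH4Cl
Reagents that add atoms: N-methoxy-N-methylacetamide, CC(=O)N(C)OC
Why: Directed ortho-metalation followed by Weinreb ketone synthesis should work because each ring hydrogen lies between an OMOM and an OTHP group that both coordinate lithium, and the N-methoxy amide stops at the ketone stage.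

Step 8
Reactants: 16 1-[2,4-bis(methoxymethoxy)-3-(3-methylbut-2-en-1-yl)-6-(oxan-2-yloxy)phenyl]ethan-1-one
Product: 17 1-[6-hydroxy-2,4-bis(methoxymethoxy)-3-(3-methylbut-2-en-1-yl)phenyl]ethan-1-one
Conditions: PPTS (cat.), MeOH, rt to 40 °C
Reagents that add atoms: none
Why: Acid-catalysed transacetalisation with methanol cleaves the aryl tetrahydropyranyl acetal much faster than aryl MOM ethers and frees only the oxygen para to the prenyl group, as a hydrogen-bonded ortho-hydroxyacetophenone.

Step 9
Reactants: 17 1-[6-hydroxy-2,4-bis(methoxymethoxy)-3-(3-methylbut-2-en-1-yl)phenyl]ethan-1-one; 18 N,N-dimethylformamide dimethyl acetal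
Product: 20 5,7-bis(methoxymethoxy)-6-(3-methylbut-2-en-1-yl)-4H-chromen-4-one, via enaminone 19 (not isolated)
Conditions: 18 (3 equiv), toluene, 90 °C; evaporate; then AcOH, CH2Cl2, 40 °C
Reagents that add atoms: N,N-dimethylformamide dimethyl acetal, COC(OC)N(C)C
Why: Condensation of the methyl ketone with the amide acetal gives the enaminone, and weak acid promotes intramolecular conjugate addition of the phenol with loss of dimethylamine (enaminone chromone synthesis); acetic acid is too weak to cleave the MOM ethers.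

Step 10
Reactants: 21 4-bromo-2-iodophenol; 4 chloromethyl methyl ether
Product: 22 4-bromo-2-iodo-1-(methoxymethoxy)benzene
Conditions: 4, iPr2NEt, CH2Cl2, 0 °C to rt
Reagents that add atoms: chloromethyl methyl ether, COCCl
Why: Simple O-alkylation of a phenol with an α-chloro ether; both halogens are inert.

Step 11
Reactants: 22 4-bromo-2-iodo-1-(methoxymethoxy)benzene; 23 geranyl bromide, (2E)-1-bromo-3,7-dimethylocta-2,6-diene
Product: 25 4-bromo-2-[(2E)-3,7-dimethylocta-2,6-dien-1-yl]-1-(methoxymethoxy)benzene, via arylmagnesium chloride 24 (not isolated)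
Conditions: iPrMgCl·LiCl (1.05 equiv), THF, −20 °C; then CuI (10 mol%), 23, −20 °C to 0 °C
Reagents that add atoms: geranyl bromide, CC(C)=CCC/C(C)=C/CBr
Why: Iodine–magnesium exchange is much faster at the iodide ortho to the chelating MOM ether than at the bromide, and copper-catalysed allylic substitution of the aryl Grignard reagent at the primary carbon of geranyl bromide keeps the E alkene.

Step 12
Reactants: 25 4-bromo-2-[(2E)-3,7-dimethylocta-2,6-dien-1-yl]-1-(methoxymethoxy)benzene; 26 triisopropyl borate; 27 water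
Product: 29 {3-[(2E)-3,7-dimethylocta-2,6-dien-1-yl]-4-(methoxymethoxy)phenyl}boronic acid, via aryllithium 28 (not isolated)
Conditions: 26, n-BuLi, THF–toluene, −78 °C to rt; then aq. NH4Cl
Reagents that add atoms: triisopropyl borate, CC(C)OB(OC(C)C)OC(C)C; water, O
Why: Bromine–lithium exchange with in situ trapping by the borate and mild hydrolysis is the standard route to arylboronic acids; at −78 °C the allylic and benzylic hydrogens are not touched.

Step 13
Reactants: 20 5,7-bis(methoxymethoxy)-6-(3-methylbut-2-en-1-yl)-4H-chromen-4-one; 29 {3-[(2E)-3,7-dimethylocta-2,6-dien-1-yl]-4-(methoxymethoxy)phenyl}boronic acid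
Product: 30 (2S)-2-{3-[(2E)-3,7-dimethylocta-2,6-dien-1-yl]-4-(methoxymethoxy)phenyl}-5,7-bis(methoxymethoxy)-6-(3-methylbut-2-en-1-yl)-2,3-dihydro-4H-chromen-4-one
Conditions: 29 (2 equiv), Pd(OCOCF3)2 (10 mol%), (R)-4-tert-butyl-2-(pyridin-2-yl)-4,5-dihydrooxazole (12 mol%), NH4PF6 (30 mol%), H2O (5 equiv), ClCH2CH2Cl, 50 °C
Reagents that add atoms: arylboronic acid 29, CC(C)=CCC/C(C)=C/Cc1cc(B(O)O)ccc1OCOC
Why: Palladium-catalysed asymmetric conjugate addition of an arylboronic acid to a chromone, in which the aryl group on divalent palladium inserts the C2=C3 bond and water protonates C3; the tert-butyl group of the (R)-pyridine-oxazoline ligand blocks one face, so the new C2 stereocentre should be set as (S) by catalyst control.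

Step 14
Reactants: 30 (2S)-2-{3-[(2E)-3,7-dimethylocta-2,6-dien-1-yl]-4-(methoxymethoxy)phenyl}-5,7-bis(methoxymethoxy)-6-(3-methylbut-2-en-1-yl)-2,3-dihydro-4H-chromen-4-one
Product: 31 (2S)-2-{3-[(2E)-3,7-dimethylocta-2,6-dien-1-yl]-4-hydroxyphenyl}-5,7-dihydroxy-6-(3-methylbut-2-en-1-yl)-2,3-dihydro-4H-chromen-4-one
Conditions: 3 M aq. HCl, MeOH, 40 °C, short reaction time
Reagents that add atoms: none
Why: Acid-catalysed acetal exchange with methanol removes all three MOM groups; the C2 centre should be untouched because flavanone ring opening needs base, and the mild, short treatment limits acid-induced cyclisation of the prenyl and geranyl groups onto the phenols.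

Compound list
1 | 2,4,6-trihydroxybenzaldehyde | O=Cc1c(O)cc(O)cc1O | starting material
2 | 3,4-dihydro-2H-pyran | C1=COCCC1 | starting material
3 | 2,6-dihydroxy-4-(oxan-2-yloxy)benzaldehyde (racemic acetal) | O=Cc1c(O)cc(OC2CCCCO2)cc1O | intermediate
4 | chloromethyl methyl ether | COCCl | starting material
5 | 2-hydroxy-6-(methoxymethoxy)-4-(oxan-2-yloxy)benzaldehyde | O=Cc1c(O)cc(OC2CCCCO2)cc1OCOC | intermediate
6 | di-tert-butyl dicarbonate | CC(C)(C)OC(=O)OC(=O)OC(C)(C)C | starting material
7 | tert-butyl [2-formyl-3-(methoxymethoxy)-5-(oxan-2-yloxy)phenyl] carbonate | CC(C)(C)OC(=O)Oc1cc(OC2CCCCO2)cc(OCOC)c1C=O | intermediate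
8 | tert-butyl [2-(hydroxymethyl)-3-(methoxymethoxy)-5-(oxan-2-yloxy)phenyl] carbonate | CC(C)(C)OC(=O)Oc1cc(OC2CCCCO2)cc(OCOC)c1CO | intermediate
9 | 2-methylprop-1-enylmagnesium bromide | CC(C)=C[Mg]Br | starting material
10 | bromomagnesium 2-{[(tert-butoxycarbonyl)oxy]methyl}-3-(methoxymethoxy)-5-(oxan-2-yloxy)phenoxide | CC(C)(C)OC(=O)OCc1c(O[Mg]Br)cc(OC2CCCCO2)cc1OCOC | intermediate
11 | 5-(methoxymethoxy)-6-methylidene-3-(oxan-2-yloxy)cyclohexa-2,4-dien-1-one | C=C1C(=O)C=C(OC2CCCCO2)C=C1OCOC | intermediate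
12 | 3-(methoxymethoxy)-2-(3-methylbut-2-en-1-yl)-5-(oxan-2-yloxy)phenol | CC(C)=CCc1c(O)cc(OC2CCCCO2)cc1OCOC | intermediate
13 | 2-[3,5-bis(methoxymethoxy)-4-(3-methylbut-2-en-1-yl)phenoxy]oxane | CC(C)=CCc1c(OCOC)cc(OC2CCCCO2)cc1OCOC | intermediate
14 | N-methoxy-N-methylacetamide | CC(=O)N(C)OC | starting material
15 | [2,4-bis(methoxymethoxy)-3-(3-methylbut-2-en-1-yl)-6-(oxan-2-yloxy)phenyl]lithium | [Li]c1c(OC2CCCCO2)cc(OCOC)c(CC=C(C)C)c1OCOC | intermediate
16 | 1-[2,4-bis(methoxymethoxy)-3-(3-methylbut-2-en-1-yl)-6-(oxan-2-yloxy)phenyl]ethan-1-one | CC(=O)c1c(OC2CCCCO2)cc(OCOC)c(CC=C(C)C)c1OCOC | intermediate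
17 | 1-[6-hydroxy-2,4-bis(methoxymethoxy)-3-(3-methylbut-2-en-1-yl)phenyl]ethan-1-one | CC(=O)c1c(O)cc(OCOC)c(CC=C(C)C)c1OCOC | intermediate
18 | N,N-dimethylformamide dimethyl acetal | COC(OC)N(C)C | starting material
19 | (2E)-3-(dimethylamino)-1-[6-hydroxy-2,4-bis(methoxymethoxy)-3-(3-methylbut-2-en-1-yl)phenyl]prop-2-en-1-one | CN(C)/C=C/C(=O)c1c(O)cc(OCOC)c(CC=C(C)C)c1OCOC | intermediate
20 | 5,7-bis(methoxymethoxy)-6-(3-methylbut-2-en-1-yl)-4H-chromen-4-one | O=c1ccoc2cc(OCOC)c(CC=C(C)C)c(OCOC)c12 | intermediate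
21 | 4-bromo-2-iodophenol | Oc1ccc(Br)cc1I | starting material
22 | 4-bromo-2-iodo-1-(methoxymethoxy)benzene | COCOc1ccc(Br)cc1I | intermediate
23 | geranyl bromide, (2E)-1-bromo-3,7-dimethylocta-2,6-diene | CC(C)=CCC/C(C)=C/CBr | starting material
24 | [5-bromo-2-(methoxymethoxy)phenyl]magnesium chloride | COCOc1ccc(Br)cc1[Mg]Cl | intermediate
25 | 4-bromo-2-[(2E)-3,7-dimethylocta-2,6-dien-1-yl]-1-(methoxymethoxy)benzene | CC(C)=CCC/C(C)=C/Cc1cc(Br)ccc1OCOC | intermediate
26 | triisopropyl borate | CC(C)OB(OC(C)C)OC(C)C | starting material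
27 | water | O | starting material
28 | {3-[(2E)-3,7-dimethylocta-2,6-dien-1-yl]-4-(methoxymethoxy)phenyl}lithium | CC(C)=CCC/C(C)=C/Cc1cc([Li])ccc1OCOC | intermediate
29 | {3-[(2E)-3,7-dimethylocta-2,6-dien-1-yl]-4-(methoxymethoxy)phenyl}boronic acid | CC(C)=CCC/C(C)=C/Cc1cc(B(O)O)ccc1OCOC | intermediate
30 | (2S)-2-{3-[(2E)-3,7-dimethylocta-2,6-dien-1-yl]-4-(methoxymethoxy)phenyl}-5,7-bis(methoxymethoxy)-6-(3-methylbut-2-en-1-yl)-2,3-dihydro-4H-chromen-4-one | CC(C)=CCC/C(C)=C/Cc1cc([C@@H]2CC(=O)c3c(cc(OCOC)c(CC=C(C)C)c3OCOC)O2)ccc1OCOC | intermediate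
31 | (2S)-2-{3-[(2E)-3,7-dimethylocta-2,6-dien-1-yl]-4-hydroxyphenyl}-5,7-dihydroxy-6-(3-methylbut-2-en-1-yl)-2,3-dihydro-4H-chromen-4-one | CC(C)=CCC/C(C)=C/Cc1cc([C@@H]2CC(=O)c3c(cc(O)c(CC=C(C)C)c3O)O2)ccc1O | target

Total step count: 14. Longest linear sequence: 11 steps (steps 1–9, 13 and 14); the ring B boronic acid takes 3 steps (10–12).

Steps most likely to fail

Step 5. The quinone methide may dimerise or oligomerise faster than the alkenyl Grignard reagent adds, or the Grignard reagent may attack the carbonate carbonyl before the alkoxide-triggered Boc transfer. The fallback sets out from 5 and comes back at 13, forming the same C1''–C2'' bond without a quinone methide. Compound 5 is alkylated with NaH and 4 to 2,6-bis(methoxymethoxy)-4-(oxan-2-yloxy)benzaldehyde F1, reduced with NaBH4 in MeOH to [2,6-bis(methoxymethoxy)-4-(oxan-2-yloxy)phenyl]methanol F2, and acylated with methyl chloroformate and pyridine to [2,6-bis(methoxymethoxy)-4-(oxan-2-yloxy)phenyl]methyl methyl carbonate F3. A benzylic Suzuki–Miyaura coupling of F3 with 4,4,5,5-tetramethyl-2-(2-methylprop-1-enyl)-1,3,2-dioxaborolane ([Pd(C3H5)Cl]2, Ph2P(CH2)5PPh2, K2CO3, DMF, 80 °C) should then give 13 directly.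

Step 13. The chromone carries two oxygen donors and may be too weak an acceptor, so that protodeboronation of the electron-rich boronic acid wins. Facial selectivity may be poor, the trisubstituted alkenes may bind the cationic palladium, or the product may lose enantiopurity by ring opening and reclosure. The fallback sets out from 17 and 25 and comes back at 30. Bromine–lithium exchange of 25 (n-BuLi, THF, −78 °C) and quenching with DMF gives 3-[(2E)-3,7-dimethylocta-2,6-dien-1-yl]-4-(methoxymethoxy)benzaldehyde F7. Claisen–Schmidt condensation of 17 with F7 (KOH, EtOH) gives (2E)-3-{3-[(2E)-3,7-dimethylocta-2,6-dien-1-yl]-4-(methoxymethoxy)phenyl}-1-[6-hydroxy-2,4-bis(methoxymethoxy)-3-(3-methylbut-2-en-1-yl)phenyl]prop-2-en-1-one F8. Oxa-Michael ring closure (NaOAc, EtOH, reflux) gives racemic 2-{3-[(2E)-3,7-dimethylocta-2,6-dien-1-yl]-4-(methoxymethoxy)phenyl}-5,7-bis(methoxymethoxy)-6-(3-methylbut-2-en-1-yl)-2,3-dihydro-4H-chromen-4-one F9. Preparative chromatography on an amylose tris(3,5-dimethylphenylcarbamate) phase then separates 30 from the (2R)-enantiomer F10, which can be re-equilibrated to F9 with base and recycled.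

Step 7. Deprotonation may occur at the benzylic and allylic CH2 of the prenyl group instead of the ring, the aryllithium may be quenched by proton transfer from that position, or the hindered aryllithium may acylate incompletely. The fallback sets out from 13 and comes back at 17, replacing lithiation by phenol-directed electrophilic substitution. PPTS in MeOH removes the acetal to give 3,5-bis(methoxymethoxy)-4-(3-methylbut-2-en-1-yl)phenol F4. Magnesium-mediated ortho-formylation (MgCl2, Et3N, paraformaldehyde, MeCN, reflux; Casnati–Skattebøl reaction) gives 6-hydroxy-2,4-bis(methoxymethoxy)-3-(3-methylbut-2-en-1-yl)benzaldehyde F5. Addition of MeMgBr (excess, THF, 0 °C) gives 2-(1-hydroxyethyl)-3,5-bis(methoxymethoxy)-4-(3-methylbut-2-en-1-yl)phenol F6, which is oxidised without purification (MnO2, CH2Cl2) to 17.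

Further compounds
F1 | step 5 | 2,6-bis(methoxymethoxy)-4-(oxan-2-yloxy)benzaldehyde | O=Cc1c(OCOC)cc(OC2CCCCO2)cc1OCOC
F2 | step 5 | [2,6-bis(methoxymethoxy)-4-(oxan-2-yloxy)phenyl]methanol | OCc1c(OCOC)cc(OC2CCCCO2)cc1OCOC
F3 | step 5 | [2,6-bis(methoxymethoxy)-4-(oxan-2-yloxy)phenyl]methyl methyl carbonate | COC(=O)OCc1c(OCOC)cc(OC2CCCCO2)cc1OCOC
F4 | step 7 | 3,5-bis(methoxymethoxy)-4-(3-methylbut-2-en-1-yl)phenol | CC(C)=CCc1c(OCOC)cc(O)cc1OCOC
F5 | step 7 | 6-hydroxy-2,4-bis(methoxymethoxy)-3-(3-methylbut-2-en-1-yl)benzaldehyde | O=Cc1c(O)cc(OCOC)c(CC=C(C)C)c1OCOC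
F6 | step 7 | 2-(1-hydroxyethyl)-3,5-bis(methoxymethoxy)-4-(3-methylbut-2-en-1-yl)phenol (racemic) | CC(O)c1c(O)cc(OCOC)c(CC=C(C)C)c1OCOC
F7 | step 13 | 3-[(2E)-3,7-dimethylocta-2,6-dien-1-yl]-4-(methoxymethoxy)benzaldehyde | CC(C)=CCC/C(C)=C/Cc1cc(C=O)ccc1OCOC
F8 | step 13 | (2E)-3-{3-[(2E)-3,7-dimethylocta-2,6-dien-1-yl]-4-(methoxymethoxy)phenyl}-1-[6-hydroxy-2,4-bis(methoxymethoxy)-3-(3-methylbut-2-en-1-yl)phenyl]prop-2-en-1-one | CC(C)=CCC/C(C)=C/Cc1cc(/C=C/C(=O)c2c(O)cc(OCOC)c(CC=C(C)C)c2OCOC)ccc1OCOC
F9 | step 13 | racemic 2-{3-[(2E)-3,7-dimethylocta-2,6-dien-1-yl]-4-(methoxymethoxy)phenyl}-5,7-bis(methoxymethoxy)-6-(3-methylbut-2-en-1-yl)-2,3-dihydro-4H-chromen-4-one | CC(C)=CCC/C(C)=C/Cc1cc(C2CC(=O)c3c(cc(OCOC)c(CC=C(C)C)c3OCOC)O2)ccc1OCOC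
F10 | step 13 | (2R)-2-{3-[(2E)-3,7-dimethylocta-2,6-dien-1-yl]-4-(methoxymethoxy)phenyl}-5,7-bis(methoxymethoxy)-6-(3-methylbut-2-en-1-yl)-2,3-dihydro-4H-chromen-4-one | CC(C)=CCC/C(C)=C/Cc1cc([C@H]2CC(=O)c3c(cc(OCOC)c(CC=C(C)C)c3OCOC)O2)ccc1OCOC
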